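- A turnover per day is the working unit for these closed flasks, in which free catalyst turns starting material and partner into target.

| flask | starting material | partner | free catalyst | remark | time |
|---|---|---|---|---|---|
| south-west | 0.15 M | 0.12 M | 1.7 mM | run made earlier |  |
| ash | 0.10 M | 0.120 M | 0.40 mM |  | 6.0 d |
| larch | 0.10 M | 0.120 M | 1.7 mM |  | 6.0 d |

- south-west (time / d: target / %, starting material / %): 0.250: 1.9, 97.3; 0.625: 4.3, 94.0; 1.67: 12.2, 86.6; 4.00: 24.9, 71.6

(standard deviation of a reading: 0.5 percentage points)

- the flask that ends with the higher amount of target, in percent of the starting material charged, or "neither" when 2 percentage points or less lies between them (ash / larch / neither)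
- final target, as a percentage of the starting material charged, in ash
- final target, as a percentage of the starting material charged, in larch

- no earlier run changes the charge of free catalyst; that part of a forecast is a guess

- The south-west run's reading at 1.67 d gives a turnover frequency N, target formed per catalyst charged per day, of 6.45 d⁻¹.
- With catalyst charge c_C, time t and starting-material charge c_A, larch has a reach φ = N·c_C·t/c_A of 65.7%, the share of the charge that turnover at this fresh rate covers.
- Ash has a smaller reach than larch, 15.5%, if the rate is first order in catalyst, which is a guess.
- By this reckoning, target should track φ in a flask well below φ = 1, and reagent depletion should take over from turnover near that crossing.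
- For a ceiling, let the rate follow partner (charge c_B) and ignore starting material: y = (c_B/c_A)(1 − exp(−φ·c_A/c_B)) gives 50.6% in larch and 14.5% in ash.
- For a floor, let the rate follow both reagents and let partner fall as a fraction as fast as starting material: with θ = φ·c_A/0.15 M, y = θ/(1 + θ) gives 30.5% in larch and 9.35% in ash.
- The forecast gives 36% for larch and, “assuming first order in catalyst (an untested guess)”, 12% for ash, and names larch; both figures lie above the floor and below the ceiling.
- The flasks give 14.2% in ash and 40.7% in larch, so larch ends higher, as forecast, and both lie inside the bracket. At the end, larch holds 10.9% side product, more than the 1.02% in ash. Target stands at 91.6% of φ in ash but 61.9% in larch: ash stays close to its reach, and larch, with the larger reach, ends further below its own.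

    catalyst intermediate C → free catalyst + target (k = 12.0 h⁻¹)
    catalyst intermediate B ⇌ by-product + catalyst intermediate C (K = 0.0390 M, k = 0.730 h⁻¹)
    partner + catalyst intermediate A ⇌ catalyst intermediate B (K = 8.30 M⁻¹, k = 62.0 M⁻¹ h⁻¹)
    starting material + free catalyst ⇌ catalyst intermediate A (K = 26.0 M⁻¹, k = 3500 M⁻¹ h⁻¹)
    target + by-product → side product (k = 0.0970 M⁻¹ h⁻¹)

- A neighbour flask is larch with 0.20 M partner, so scaling N in proportion to partner, as an estimate, gives φ = 110%, past the crossing, and target should fall further below φ. It gives 51.4%, which is 46.7% of φ, less than in larch.

The numbers in the tables come from a simulation with constants of no real substance.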